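**Plan**
- Retrosynthesis: the three phenolic OH and two CHO groups go back to a 2-alkyl-3,5-dimethoxyphenol. Both bonds at the benzylic carbon (aryl C–CH and CH–CH2 of the isobutyl group) are then cut together, leaving 3,5-dimethoxyphenol, isobutylmagnesium bromide and a eudesmane-4,11-diol with CHO on C1. Ring A of that aldehyde is cut at C1–C10 and C4–C5 (Robinson annulation) back to carone, made from (S)-carvone.
- Enabling feature: the benzylic CH bears isobutyl, ring carbon C1 (the ring A CH next to quaternary C10) and an arene carbon ortho to a phenolic OH. It is therefore the methide carbon of an ortho-quinone methide that a phenoxide and a C1 aldehyde can build.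
- Forward order: ring B is the carvone ring. A gem-dimethylcyclopropane (C6–C7–C11) is fused to it, ring A is annulated, the cyclopropane is opened to the C11 carbinol, ring A is adjusted at C1, C5 and C4, then arene and isobutyl are joined at the C1 aldehyde. Formylation and demethylation finish.
- Stereochemistry: C7 from (S)-carvone; C10 by Michael addition anti to the cyclopropane; C1 by hydrogenation anti to the C10 methyl; C5 by suprafacial hydrogen delivery from an allylic diazene; C4 by trans-diaxial bromohydrin opening; the benzylic centre by 1,2-induction from C1 in the quinone methide.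

Key step: step 14

Remark: α/β refer to the usual eudesmane drawing (C10 top centre, ring A left), in which this antipodal skeleton has its C10 methyl α; dihydrocarvone and carone are used as mixtures at the methyl-bearing carbon and the annulation products as C1 epimer mixtures, since these centres are reset in steps 5 and 7–8.

**Route**

Step 1
Reactants: 1 1-bromobutan-2-one
Product: 3 1-(triphenyl-λ5-phosphanylidene)butan-2-one, via phosphonium bromide 2 (not isolated)
Conditions: PPh3, CH2Cl2, rt; then 2 M aq. NaOH
Reagents that add atoms: triphenylphosphine, c1ccc(cc1)P(c1ccccc1)c1ccccc1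
Why: SN2 quaternisation of PPh3 by the α-bromoketone and deprotonation give the acyl-stabilised Wittig ylide.

Step 2
Reactants: 3 1-(triphenyl-λ5-phosphanylidene)butan-2-one; 4 ethyl glyoxylate
Product: 5 ethyl (E)-4-oxohex-2-enoate
Conditions: CH2Cl2, 0 °C → rt
Reagents that add atoms: none
Why: Wittig olefination of the reactive glyoxylate aldehyde by a stabilised ylide, which should give the (E)-alkene.

Step 3
Reactants: 6 (S)-(+)-carvone
Product: 7 (2S,5S)-dihydrocarvone
Conditions: LiBH(s-Bu)3, THF, −78 °C; then H2O
Reagents that add atoms: none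
Why: conjugate hydride reduction of the β-unsubstituted enone, which leaves the isopropenyl-bearing stereocentre untouched.

Step 4
Reactants: 7 (2S,5S)-dihydrocarvone
Product: 9 (1R,3S,6S)-3,7,7-trimethylbicyclo[4.1.0]heptan-2-one (carone), via tertiary bromide 8 (not isolated)
Conditions: HBr (33% in AcOH), 0 °C; then KOH, MeOH, 0 °C → rt
Reagents that add atoms: none
Why: Markovnikov hydrobromination of the isopropenyl group, then the C6 enolate displaces the tertiary bromide (1,3-elimination) to give the necessarily cis-fused gem-dimethylcyclopropane with the carvone stereocentre retained.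

Step 5
Reactants: 9 carone; 5 ethyl (E)-4-oxohex-2-enoate
Product: 11 ethyl 6,11-cyclo-3-oxoeudesm-4-ene-1-carboxylate (C1 epimers), via Michael adduct 10 (not isolated)
Conditions: NaOEt, EtOH, 0 °C → rt; then reflux
Reagents that add atoms: none
Why: Robinson annulation in which carone can enolise only toward its methyl-bearing carbon (the other α-carbon is a cyclopropane bridgehead), the enolate adds to the alkene carbon β to the ketone of 5 on the face opposite to the gem-dimethylcyclopropane (C10 methyl cis to C11), and aldol condensation of the ethyl ketone onto the ring carbonyl closes ring A.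

Step 6
Reactants: 11 tricyclic enone ester
Product: 12 ethyl 11-hydroxy-3-oxoeudesm-4-ene-1-carboxylate (C1 epimers)
Conditions: 10% aq. H2SO4, THF, rt
Reagents that add atoms: water, O
Why: acid-catalysed homoconjugate addition in which the protonated enone opens the conjugated cyclopropane at C6–C11 to the tertiary C11 cation, water is captured and the dienol returns to the Δ4-enone, with C7 and C10 untouched.

Step 7
Reactants: 12 ethyl 11-hydroxy-3-oxoeudesm-4-ene-1-carboxylate
Product: 13 ethyl 11-hydroxy-3-oxoeudesma-1,4-diene-1-carboxylate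
Conditions: IBX, DMSO/toluene, 70 °C
Reagents that add atoms: none
Why: IBX dehydrogenation on the α′ side of the enone (C1–C2, where C1–H is also activated by the ester) should give the cross-conjugated dienone, so both C1 epimers converge while the tertiary alcohol cannot be oxidised.

Step 8
Reactants: 13 dienone ester
Product: 14 ethyl 11-hydroxy-3-oxoeudesm-4-ene-1α-carboxylate
Conditions: H2 (1 atm), Pd/C, EtOAc, rt
Reagents that add atoms: none
Why: catalytic hydrogenation of the electron-poor trisubstituted C1=C2 bond (the tetrasubstituted 4-methyl enone is far slower) from the face opposite to the C10 methyl, as in additions to C1 of steroidal 1,4-dien-3-ones, sets C1 with H β and the ester α.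

Step 9
Reactants: 14 ethyl 11-hydroxy-3-oxoeudesm-4-ene-1α-carboxylate
Product: 15 ethyl 3α,11-dihydroxyeudesm-4-ene-1α-carboxylate
Conditions: NaBH4, CeCl3·7H2O, MeOH, −78 °C
Reagents that add atoms: none
Why: Luche 1,2-reduction in which hydride attacks C3 axially from the β-face (opposite to the C10 methyl, with only C1–H axial on that face), giving the pseudo-equatorial 3α-alcohol.

Step 10
Reactants: 15 ethyl 3α,11-dihydroxyeudesm-4-ene-1α-carboxylate
Product: 18 ethyl 11-hydroxy-5β-eudesm-3-ene-1α-carboxylate, via sulfonylhydrazine 16 (not isolated), via allylic diazene 17 (not isolated)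
Conditions: PPh3, DEAD, 2-nitrobenzenesulfonylhydrazide, THF, −30 °C → rt
Reagents that add atoms: none
Why: Mitsunobu displacement of the secondary allylic alcohol with inversion gives 16, loss of sulfinic acid gives the 3β-diazene 17, and its retro-ene loss of N2 delivers hydrogen suprafacially to C5 (reductive 1,3-transposition), so C5–H becomes β (trans to the C10 methyl) and the alkene moves to C3=C4.

Step 11
Reactants: 18 ethyl 11-hydroxy-5β-eudesm-3-ene-1α-carboxylate
Product: 19 ethyl 3β-bromo-4α,11-dihydroxy-5β-eudesmane-1α-carboxylate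
Conditions: NBS, THF/H2O, 0 °C
Reagents that add atoms: N-bromosuccinimide, O=C1CCC(=O)N1Br; water, O
Why: bromohydrin formation in which the bromonium ion forms on the β-face, away from the axial C10 methyl, and water opens it anti at tertiary C4 (Markovnikov and trans-diaxial, Fürst–Plattner rule), giving the axial 4α-OH with the C4 methyl equatorial.

Step 12
Reactants: 19 bromohydrin ester
Product: 21 1α-(hydroxymethyl)-5β-eudesmane-4α,11-diol, via epoxy diol 20 (not isolated)
Conditions: LiAlH4, THF, 0 °C → reflux; then H2O, aq. NaOH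
Reagents that add atoms: none
Why: LiAlH4 reduces the ester to the primary alcohol and removes bromine, since the trans-diaxial bromohydrin alkoxide closes to the α-epoxide 20, which hydride opens at secondary C3 (trans-diaxial) with the C4 carbinol configuration kept.

Step 13
Reactants: 21 triol
Product: 22 4α,11-dihydroxy-5β-eudesmane-1α-carbaldehyde
Conditions: Dess–Martin periodinane, CH2Cl2, 0 °C → rt
Reagents that add atoms: none
Why: Dess–Martin oxidation of the only oxidisable (primary) alcohol under non-basic conditions that should leave the C1 stereocentre alone.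

Step 14
Reactants: 22 4α,11-dihydroxy-5β-eudesmane-1α-carbaldehyde; 23 3,5-dimethoxyphenol; 24 isobutylmagnesium bromide
Product: 29 2-[(1R)-1-(4α,11-dihydroxy-5β-eudesman-1α-yl)-3-methylbutyl]-3,5-dimethoxyphenol, via hydroxybenzyl adduct 25 (not isolated), via aryl carbonate 26 (not isolated), via benzylic carbonate 27 (not isolated), via quinone methide 28 (not isolated)
Conditions: 23, EtMgBr, Et2O then CH2Cl2, 0 °C; 22, −20 °C → rt; Boc2O, THF, −40 °C; 24 (excess), −78 °C → rt; then H2O
Reagents that add atoms: none
Why: Proposed new method: the bromomagnesium phenoxide of 23 binds the aldehyde and attacks it through an ortho carbon in a six-membered chelate to give 25 as its magnesium salt; Boc2O acylates the phenoxide oxygen (26), the Grignard reagent deprotonates the benzylic hydroxyl, the Boc group migrates to it (27), the phenoxide expels tert-butyl carbonate to give ortho-quinone methide 28, and a second molecule of i-BuMgBr adds 1,4 to the methide carbon with return of aromaticity. The closest known reaction types are the ortho-hydroxyalkylation of magnesium phenoxides with aldehydes and the generation of ortho-quinone methides from O-Boc salicyl alcohols by Grignard reagents followed by their 1,4-addition; new is their union in one flask on an α-branched aldehyde next to a quaternary carbon. No ring is closed. The benzylic stereocentre is controlled by 1,2-induction from C1: in the methide conformer with C1–H in the plane of the exocyclic double bond (least allylic strain) the quaternary C10 shields one face and the Grignard reagent enters from the C2 side, which gives the (R) centre of the target. The step needs ortho- over para-attack of the phenoxide (magnesium chelation; the two ortho carbons are equivalent), 1,4- over 1,2-addition (rearomatisation) and capture of 28 before it tautomerises to a vinylphenol or adds a second phenoxide (it is generated cold in excess Grignard reagent with only one equivalent of phenoxide); the two tertiary hydroxyls are carried as magnesium alkoxides.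

Step 15
Reactants: 29 2-alkyl-3,5-dimethoxyphenol
Product: 30 2-[(1R)-1-(4α,11-dihydroxy-5β-eudesman-1α-yl)-3-methylbutyl]-1,3,5-trimethoxybenzene
Conditions: MeI, K2CO3, acetone, reflux
Reagents that add atoms: iodomethane, CI
Why: Williamson etherification of the phenoxide, as carbonate does not deprotonate the tertiary alcohols.

Step 16
Reactants: 30 trimethyl ether
Product: 31 1,3-dibromo-5-[(1R)-1-(4α,11-dihydroxy-5β-eudesman-1α-yl)-3-methylbutyl]-2,4,6-trimethoxybenzene
Conditions: NBS (2 equiv), MeCN, 0 °C
Reagents that add atoms: N-bromosuccinimide, O=C1CCC(=O)N1Br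
Why: electrophilic aromatic bromination at the only two free ring positions, each activated by three methoxy groups.

Step 17
Reactants: 31 dibromide
Product: 32 5-[(1R)-1-(4α,11-dihydroxy-5β-eudesman-1α-yl)-3-methylbutyl]-2,4,6-trimethoxybenzene-1,3-dicarbaldehyde
Conditions: t-BuLi (excess), THF, −78 °C; DMF, −78 → 0 °C; then H2O
Reagents that add atoms: N,N-dimethylformamide, CN(C)C=O
Why: after deprotonation of the two hydroxyls, double bromine–lithium exchange gives a bis(aryllithium) whose lithium atoms each sit between two methoxy groups, and formylation with DMF should give the dialdehyde.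

Step 18
Reactants: 32 dialdehyde trimethyl ether
Product: 33 5-[(1R)-1-(4α,11-dihydroxy-5β-eudesman-1α-yl)-3-methylbutyl]-2,4,6-trihydroxybenzene-1,3-dicarbaldehyde (CNP0409870.6)
Conditions: NaSEt (excess), DMF, 120 °C; then 1 M HCl
Reagents that add atoms: none
Why: SN2 demethylation by thiolate at the three O-methyl carbons, each methoxy being ortho or para to a formyl group so that the phenoxide leaves readily, while tertiary alcohols, aldehydes without α-hydrogen and all stereocentres are inert.

**Compound list**

1 | 1-bromobutan-2-one | CCC(=O)CBr | starting material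
2 | (2-oxobutyl)triphenylphosphonium bromide | CCC(=O)C[P+](c1ccccc1)(c1ccccc1)c1ccccc1.[Br-] | intermediate (not isolated)
3 | 1-(triphenyl-λ5-phosphanylidene)butan-2-one | CCC(=O)C=P(c1ccccc1)(c1ccccc1)c1ccccc1 | intermediate
4 | ethyl glyoxylate | CCOC(=O)C=O | starting material
5 | ethyl (E)-4-oxohex-2-enoate | CCOC(=O)/C=C/C(=O)CC | intermediate
6 | (S)-(+)-carvone | CC1=CC[C@@H](CC1=O)C(C)=C | starting material
7 | (2S,5S)-2-methyl-5-(prop-1-en-2-yl)cyclohexan-1-one (trans-dihydrocarvone; C2 epimer also present) | C[C@H]1CC[C@@H](CC1=O)C(C)=C | intermediate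
8 | (2S,5S)-5-(2-bromopropan-2-yl)-2-methylcyclohexan-1-one | C[C@H]1CC[C@@H](CC1=O)C(C)(C)Br | intermediate (not isolated)
9 | (1R,3S,6S)-3,7,7-trimethylbicyclo[4.1.0]heptan-2-one (carone; C3 epimer also present) | C[C@H]1CC[C@H]2[C@@H](C1=O)C2(C)C | intermediate
10 | ethyl 4-oxo-2-[(1R,6S)-3,7,7-trimethyl-2-oxobicyclo[4.1.0]heptan-3-yl]hexanoate, chain trans to the cyclopropane CMe2 (C2 epimers) | CCC(=O)CC(C(=O)OCC)[C@@]1(C)CC[C@H]2[C@@H](C1=O)C2(C)C | intermediate (not isolated)
11 | ethyl 6,11-cyclo-3-oxoeudesm-4-ene-1-carboxylate, cyclopropane and C10 methyl α (C1 epimers) | CCOC(=O)C1CC(=O)C(C)=C2[C@@H]3[C@H](CC[C@]12C)C3(C)C | intermediate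
12 | ethyl 11-hydroxy-3-oxoeudesm-4-ene-1-carboxylate, 7α side chain, 10α-methyl (C1 epimers) | CCOC(=O)C1CC(=O)C(C)=C2C[C@@H](C(C)(C)O)CC[C@]12C | intermediate
13 | ethyl 11-hydroxy-3-oxoeudesma-1,4-diene-1-carboxylate | CCOC(=O)C1=CC(=O)C(C)=C2C[C@@H](C(C)(C)O)CC[C@]12C | intermediate
14 | ethyl 11-hydroxy-3-oxoeudesm-4-ene-1α-carboxylate | CCOC(=O)[C@H]1CC(=O)C(C)=C2C[C@@H](C(C)(C)O)CC[C@]12C | intermediate
15 | ethyl 3α,11-dihydroxyeudesm-4-ene-1α-carboxylate | CCOC(=O)[C@H]1C[C@@H](O)C(C)=C2C[C@@H](C(C)(C)O)CC[C@]12C | intermediate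
16 | ethyl 11-hydroxy-3β-[1-(2-nitrophenylsulfonyl)hydrazin-1-yl]eudesm-4-ene-1α-carboxylate | CCOC(=O)[C@H]1C[C@H](N(N)S(=O)(=O)c3ccccc3[N+](=O)[O-])C(C)=C2C[C@@H](C(C)(C)O)CC[C@]12C | intermediate (not isolated)
17 | ethyl 3β-diazenyl-11-hydroxyeudesm-4-ene-1α-carboxylate | CCOC(=O)[C@H]1C[C@H](N=N)C(C)=C2C[C@@H](C(C)(C)O)CC[C@]12C | intermediate (not isolated)
18 | ethyl 11-hydroxy-5β-eudesm-3-ene-1α-carboxylate (trans ring fusion) | CCOC(=O)[C@H]1CC=C(C)[C@H]2C[C@@H](C(C)(C)O)CC[C@]12C | intermediate
19 | ethyl 3β-bromo-4α,11-dihydroxy-5β-eudesmane-1α-carboxylate (4β-methyl) | CCOC(=O)[C@H]1C[C@H](Br)[C@@](C)(O)[C@H]2C[C@@H](C(C)(C)O)CC[C@]12C | intermediate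
20 | 3α,4α-epoxy-1α-(hydroxymethyl)-5β-eudesman-11-ol | OC[C@H]1C[C@H]3O[C@@]3(C)[C@H]2C[C@@H](C(C)(C)O)CC[C@]12C | intermediate (not isolated)
21 | 1α-(hydroxymethyl)-5β-eudesmane-4α,11-diol | OC[C@H]1CC[C@@](C)(O)[C@H]2C[C@@H](C(C)(C)O)CC[C@]12C | intermediate
22 | 4α,11-dihydroxy-5β-eudesmane-1α-carbaldehyde | O=C[C@H]1CC[C@@](C)(O)[C@H]2C[C@@H](C(C)(C)O)CC[C@]12C | intermediate
23 | 3,5-dimethoxyphenol | COc1cc(O)cc(OC)c1 | starting material
24 | isobutylmagnesium bromide | CC(C)C[Mg]Br | starting material
25 | 2-[hydroxy(4α,11-dihydroxy-5β-eudesman-1α-yl)methyl]-3,5-dimethoxyphenol (carbinol epimers; present as magnesium salt) | COc1cc(O)c(C(O)[C@H]2CC[C@@](C)(O)[C@H]3C[C@@H](C(C)(C)O)CC[C@]23C)c(OC)c1 | intermediate (not isolated)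
26 | tert-butyl aryl carbonate of 25 (Boc on the phenol oxygen) | COc1cc(OC(=O)OC(C)(C)C)c(C(O)[C@H]2CC[C@@](C)(O)[C@H]3C[C@@H](C(C)(C)O)CC[C@]23C)c(OC)c1 | intermediate (not isolated)
27 | benzylic tert-butyl carbonate of 25 (Boc on the benzylic oxygen) | COc1cc(O)c(C(OC(=O)OC(C)(C)C)[C@H]2CC[C@@](C)(O)[C@H]3C[C@@H](C(C)(C)O)CC[C@]23C)c(OC)c1 | intermediate (not isolated)
28 | 6-[(4α,11-dihydroxy-5β-eudesman-1α-yl)methylidene]-3,5-dimethoxycyclohexa-2,4-dien-1-one (drawn Z; the geometry does not enter the facial argument) | COC1=CC(=O)/C(=C\[C@H]2CC[C@@](C)(O)[C@H]3C[C@@H](C(C)(C)O)CC[C@]23C)C(OC)=C1 | intermediate (not isolated)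
29 | 2-[(1R)-1-(4α,11-dihydroxy-5β-eudesman-1α-yl)-3-methylbutyl]-3,5-dimethoxyphenol | CC(C)C[C@@H](c1c(O)cc(OC)cc1OC)[C@H]1CC[C@@](C)(O)[C@H]2C[C@@H](C(C)(C)O)CC[C@]12C | intermediate
30 | 2-[(1R)-1-(4α,11-dihydroxy-5β-eudesman-1α-yl)-3-methylbutyl]-1,3,5-trimethoxybenzene | CC(C)C[C@@H](c1c(OC)cc(OC)cc1OC)[C@H]1CC[C@@](C)(O)[C@H]2C[C@@H](C(C)(C)O)CC[C@]12C | intermediate
31 | 1,3-dibromo-5-[(1R)-1-(4α,11-dihydroxy-5β-eudesman-1α-yl)-3-methylbutyl]-2,4,6-trimethoxybenzene | CC(C)C[C@@H](c1c(OC)c(Br)c(OC)c(Br)c1OC)[C@H]1CC[C@@](C)(O)[C@H]2C[C@@H](C(C)(C)O)CC[C@]12C | intermediate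
32 | 5-[(1R)-1-(4α,11-dihydroxy-5β-eudesman-1α-yl)-3-methylbutyl]-2,4,6-trimethoxybenzene-1,3-dicarbaldehyde | CC(C)C[C@@H](c1c(OC)c(C=O)c(OC)c(C=O)c1OC)[C@H]1CC[C@@](C)(O)[C@H]2C[C@@H](C(C)(C)O)CC[C@]12C | intermediate
33 | CNP0409870.6; benzylic (R), 1R,4R,5S,7S,10R | CC(C)C[C@@H](c1c(O)c(C=O)c(O)c(C=O)c1O)[C@H]1CC[C@@](C)(O)[C@H]2C[C@@H](C(C)(C)O)CC[C@]12C | target

**Counts**

Total steps: 18. Longest linear sequence: 16 steps (6 to 33, steps 3–18).

**Steps most likely to fail**

Step 14 (proposed new method). The quinone methide may be lost before the Grignard reagent reaches it, through tautomerisation to the vinylphenol, addition of a second phenoxide, or reversible capture by the C4 alkoxide. The hindered aldehyde may also resist the phenoxide, or facial selectivity may be poor. The fallback uses known reactions and sets out from 22. 2,4,6-Trimethoxyphenyllithium (1,3,5-trimethoxybenzene, n-BuLi, THF, 0 °C; excess to cover the two hydroxyls) adds to the aldehyde to give the benzylic alcohol F1. BF3·OEt2 in CH2Cl2 at −78 °C should ionise this trioxygenated benzylic alcohol far more readily than the tertiary carbinols, and methallyltrimethylsilane traps the cation (Hosomi–Sakurai-type substitution, anti to C10 by the same 1,2-induction) to give the methallyl compound F2. Hydrogenation (H2, Pd/C) of its 1,1-disubstituted alkene gives 30, where the route is rejoined; 29 and step 15 are bypassed.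

Step 5. The hindered tertiary enolate may act as a base toward 5, ethoxide may add to or oligomerise 5, or bond formation next to the ester may be too slow. The fallback sets out from 9. LDA and Me3SiCl give the only possible silyl enol ether, the trimethylsilyl enol ether F3. A Mukaiyama–Michael addition to 5 (Sc(OTf)3, CH2Cl2, −78 °C) under non-basic conditions gives, after desilylation, the diketo ester 10, which is cyclised separately (NaOEt, EtOH) to 11.

Step 10. The Mitsunobu displacement at the allylic carbon next to the 4-methyl group may be slow or may ionise, eroding the inversion on which the trans ring fusion depends. The fallback sets out from 15. Formylation of the secondary hydroxyl (formic acetic anhydride, pyridine, 0 °C) gives the allylic formate F4. Pd(acac)2 and P(n-Bu)3 in dioxane at reflux then effect formate hydrogenolysis (Tsuji–Trost type): zerovalent palladium ionises the formate with inversion, and the hydride formed by loss of CO2 is delivered from palladium to the ring-fusion carbon C5 on the β-face, giving 18 directly.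

**Further compounds**

F1 | step 14 | (4α,11-dihydroxy-5β-eudesman-1α-yl)(2,4,6-trimethoxyphenyl)methanol (carbinol epimers) | COc1cc(OC)c(C(O)[C@H]2CC[C@@](C)(O)[C@H]3C[C@@H](C(C)(C)O)CC[C@]23C)c(OC)c1
F2 | step 14 | 2-[(1R)-1-(4α,11-dihydroxy-5β-eudesman-1α-yl)-3-methylbut-3-enyl]-1,3,5-trimethoxybenzene | CC(=C)C[C@@H](c1c(OC)cc(OC)cc1OC)[C@H]1CC[C@@](C)(O)[C@H]2C[C@@H](C(C)(C)O)CC[C@]12C
F3 | step 5 | trimethyl{[(1R,6S)-3,7,7-trimethylbicyclo[4.1.0]hept-2-en-2-yl]oxy}silane | CC=1CC[C@H]2[C@@H](C1O[Si](C)(C)C)C2(C)C
F4 | step 10 | ethyl 3α-(formyloxy)-11-hydroxyeudesm-4-ene-1α-carboxylate | CCOC(=O)[C@H]1C[C@@H](OC=O)C(C)=C2C[C@@H](C(C)(C)O)CC[C@]12C
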